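Readings and results were computed with constants of no real substance, and the scatter is random.

In the ash run L read 0.1% at 8.00 min although J had already fallen to 37.4%, and in the hotter oak run L read 1.0% at 2.00 min with J at 32.2%. So L behaved like a signal behind a dead time, which chemists call an induction period, and I had to decide which of the next flasks deserved charging.

| flask | J | temperature | remark | time |
|---|---|---|---|---|
| ash | 0.016 M | 28 °C | run made earlier |  |
| oak | 0.024 M | 44 °C | run made earlier |  |
| epsilon | 0.032 M |  | at 20 °C until 8.0 min, from then on at 50 °C | 12 min |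
| eta | 0.032 M | 20 °C |  | 12 min |
| alpha | 0.032 M | 50 °C |  | 12 min |
| beta | 0.032 M | 35 °C |  | 12 min |

| run | time / min | L / % | J / % |
|---|---|---|---|
| ash | 3.00 | 0 | 65.9 |
| ash | 6.00 | 0 | 46.6 |
| ash | 8.00 | 0.1 | 37.4 |
| ash | 12.0 | 1.7 | 26.5 |
| ash | 15.0 | 3.2 | 20.4 |
| oak | 0.417 | 0.7 | 75.2 |
| oak | 1.33 | 0.7 | 45.6 |
| oak | 2.00 | 1.0 | 32.2 |
| oak | 3.00 | 4.0 | 21.6 |
| oak | 5.00 | 12.7 | 9.7 |

(scatter of a reading: 0.5 percentage points)



- the best flask by amount of L, in percent of the J charged; "all alike" if 1.5 percentage points covers them all (epsilon / eta / alpha / beta / all alike)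
- amount of L at the end, in percent of the J charged, epsilon
- amount of L at the end, in percent of the J charged, eta
- amount of L at the end, in percent of the J charged, alpha
- amount of L at the end, in percent of the J charged, beta

I took the lag of a run as the time at which the line through its last two L readings meets zero:

lag, ash = 8.60 min

lag, oak = 2.08 min

These are readings, and rough ones: the ash line rests on a rise of 1.5 percentage points with a scatter of 0.5 points. The charges also differed, c_J being 0.016 M and 0.024 M, but I set that aside and gave the change in lag to temperature. R times the logarithm of the ratio of the lags, divided by the difference of the reciprocal temperatures, then gave 70.4 kJ mol⁻¹, the lag energy, which stretches the lag as a flask is cooled. From it I reckoned: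

lag at 20 °C = 18.5 min

lag at 35 °C = 4.54 min

lag at 50 °C = 1.27 min

Eta's 12 min is shorter than its lag, so I left eta out as a source of L. For epsilon, my first answer restarted the clock at the change, giving an onset at 9.27 min. Going round once more, I credited the cold minutes with the 43.2% of the lag they had used, and the onset moved to

8.72 min

Alpha had 10.7 min past its lag, more than beta's 7.46 min or epsilon's 3.28 min, so I chose alpha to charge first. My lags give times and no amounts.

The forecast also put alpha first, with L at 58% in alpha, 22% in epsilon, 9% in beta and 0.2% in eta, on the ground that “L is not made directly”.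

The flask gave alpha as best, with L at 58.9% in alpha, 20.4% in epsilon, 10.0% in beta and 0.108% in eta.

    2 J → E (k = 0.220 M⁻¹ s⁻¹, Ea = 51.0 kJ mol⁻¹)
    D → Z (k = 0.00940 s⁻¹, Ea = 81.0 kJ mol⁻¹)
    Z → X (k = 0.00910 s⁻¹, Ea = 86.0 kJ mol⁻¹)
    J → D (k = 0.00930 s⁻¹, Ea = 84.0 kJ mol⁻¹)
    X → L (k = 0.0700 s⁻¹, Ea = 73.0 kJ mol⁻¹)
    (constants at 50 °C)

In epsilon, L stood at 0.0282% at the change, 8.00 min, with D at 10.6% and Z at 1.22% at that moment, and L stood at 20.4% at 12.0 min. The lag energy then goes to a flask like eta kept at 45 °C: it gives a lag of 1.91 min, so 12 min spans 6.28 lags, and that flask held L at 45.2%.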